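**Retrosynthetic overview**

1. The target (7R,8S)-acetate comes from acetylation of the erythro C7 alcohol, which comes from chelation-controlled reduction of the (8S)-aryl ketone (C7 = benzylic carbon, C8 = aryloxy carbon, C9 = methyl).
2. The strategy rests on ring A being a 1-acyl-3,4-dimethoxybenzene: C2–C3(OMe)–C4(OMe)–C5 are the four carbons of symmetric 2,3-dimethoxybuta-1,3-diene, and the C1–C6 edge is an alkyne carrying the C7(=O)–C8–C9 chain.
3. Ring A is therefore made by a Diels–Alder reaction (bonds C1–C2 and C5–C6) of a terminal ynone with the diene, followed by dehydrogenation of the 1,4-cyclohexadiene.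
4. The ynone comes from a Weinreb amide and ethynylmagnesium bromide; the C8–O–C4' ether and the C8 stereocentre come from Mitsunobu inversion of methyl (R)-lactate with 4-allyl-2,6-dimethoxyphenol.
5. Ring order: ring B (the allyl-dimethoxyphenoxy ring) is bought intact; ring A is the only ring built, closed in step 4 and aromatised in step 5.

Key step: step 4

Remark: 2,3-dimethoxybuta-1,3-diene is taken as a purchased compound, and Zn(BH4)2 is used as a pre-formed ethereal solution.

**Route**

Step 1
Reactants: 1 methyl (R)-lactate; 2 4-allyl-2,6-dimethoxyphenol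
Product: 3 methyl (S)-2-(4-allyl-2,6-dimethoxyphenoxy)propanoate
Conditions: PPh3, DIAD, THF, 0 °C → rt
Reagents that add atoms: none
Why: Mitsunobu etherification, in which the phenoxide (pKa about 10) displaces the lactate oxyphosphonium by SN2 at the ester-activated secondary carbon with clean inversion, so (R)-lactate sets C8 as S.

Step 2
Reactants: 3 methyl (S)-2-(4-allyl-2,6-dimethoxyphenoxy)propanoate
Product: 4 (S)-2-(4-allyl-2,6-dimethoxyphenoxy)-N-methoxy-N-methylpropanamide
Conditions: MeNH(OMe)·HCl (1.5 equiv), i-PrMgCl (3.0 equiv), THF, −20 → 0 °C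
Reagents that add atoms: N,O-dimethylhydroxylamine hydrochloride, CNOC.Cl
Why: Weinreb amide formation by aminolysis of the ester with the chloromagnesium amide made in the flask, a weakly basic nucleophile that should leave the C8 hydrogen in place at low temperature.

Step 3
Reactants: 4 (S)-2-(4-allyl-2,6-dimethoxyphenoxy)-N-methoxy-N-methylpropanamide; 5 ethynylmagnesium bromide
Product: 6 (S)-4-(4-allyl-2,6-dimethoxyphenoxy)pent-1-yn-3-one
Conditions: HC≡CMgBr (0.5 M in THF, 2.5 equiv), THF, 0 °C; cannulate into cold 1 M HCl
Reagents that add atoms: none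
Why: Weinreb ketone synthesis, in which the chelated tetrahedral magnesium adduct blocks over-addition and enolisation at C8 until the quench, and the inverse acidic quench protonates the released amine before it can add to the ynone.

Step 4
Reactants: 6 (S)-4-(4-allyl-2,6-dimethoxyphenoxy)pent-1-yn-3-one; 7 2,3-dimethoxybuta-1,3-diene
Product: 8 (S)-2-(4-allyl-2,6-dimethoxyphenoxy)-1-(4,5-dimethoxycyclohexa-1,4-dien-1-yl)propan-1-one
Conditions: 7 (3 equiv), BHT (cat.), toluene, 80–100 °C, sealed tube, Ar, acid-free glassware; concentrate and use directly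
Reagents that add atoms: none
Why: A concerted, suprafacial thermal [4+2] cycloaddition of normal electron demand joins the carbonyl-activated alkyne of 6 (LUMO lowered by the C7 ketone) to the electron-rich s-cis diene 7, forming C1–C2 and C5–C6 in one event. The closest known reaction type is the Diels–Alder reaction of acetylenic ketones and esters with 2,3-dialkoxybuta-1,3-dienes, which gives 1,2-dialkoxycyclohexa-1,4-dienes that are aromatised afterwards. Ring A is closed as a six-membered carbocycle by intermolecular [4+2] annulation, the alkyne supplying C1 and C6 and the diene C2–C5. No stereocentre is created, and C8 from step 1 should be carried through because the medium holds neither acid nor base and the ketone is not enolised. The step needs chemoselectivity for the ynone over the isolated allyl alkene of ring B, which the conjugative activation of the alkyne secures, and it has no regiochemical issue because the diene is symmetric, so both methoxy groups must end up meta and para to the acyl carbon. BHT and an inert atmosphere suppress radical polymerisation of the diene and premature air oxidation of the adduct.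

Step 5
Reactants: 8 (S)-2-(4-allyl-2,6-dimethoxyphenoxy)-1-(4,5-dimethoxycyclohexa-1,4-dien-1-yl)propan-1-one
Product: 9 (S)-2-(4-allyl-2,6-dimethoxyphenoxy)-1-(3,4-dimethoxyphenyl)propan-1-one
Conditions: DDQ (1.05 equiv), toluene, 0 °C; filter, wash with aq. NaHCO3
Reagents that add atoms: none
Why: DDQ dehydrogenation, in which hydride abstraction from a doubly allylic, enol-ether-activated ring CH2 and proton loss should aromatise the 1,4-cyclohexadiene far faster at 0 °C than DDQ attacks the allyl group or ring B, under neutral conditions that leave C8 alone.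

Step 6
Reactants: 9 (S)-2-(4-allyl-2,6-dimethoxyphenoxy)-1-(3,4-dimethoxyphenyl)propan-1-one
Product: 10 (1R,2S)-2-(4-allyl-2,6-dimethoxyphenoxy)-1-(3,4-dimethoxyphenyl)propan-1-ol
Conditions: Zn(BH4)2, Et2O, −40 → 0 °C; aq. NH4Cl
Reagents that add atoms: none
Why: Chelation-controlled (Cram cyclic model) hydride reduction, in which divalent zinc bridges the C7 carbonyl oxygen and the C8 ether oxygen (assisted by an ortho methoxy group of ring B) and hydride arrives on the face flanked by the C8 hydrogen and not by the C9 methyl, which should set C7 as R (erythro).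

Step 7
Reactants: 10 (1R,2S)-2-(4-allyl-2,6-dimethoxyphenoxy)-1-(3,4-dimethoxyphenyl)propan-1-ol
Product: 11 Maceneolignan H, (1R,2S)-2-(4-allyl-2,6-dimethoxyphenoxy)-1-(3,4-dimethoxyphenyl)propyl acetate
Conditions: Ac2O, pyridine, DMAP (cat.), CH2Cl2, rt
Reagents that add atoms: acetic anhydride, CC(=O)OC(C)=O
Why: DMAP-catalysed O-acylation of the secondary benzylic alcohol, which takes place at oxygen and so retains both stereocentres.

**Compound list**

1 | methyl (R)-lactate | C[C@@H](O)C(=O)OC | starting material
2 | 4-allyl-2,6-dimethoxyphenol | C=CCc1cc(OC)c(O)c(OC)c1 | starting material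
3 | methyl (S)-2-(4-allyl-2,6-dimethoxyphenoxy)propanoate | C=CCc1cc(OC)c(O[C@@H](C)C(=O)OC)c(OC)c1 | intermediate
4 | (S)-2-(4-allyl-2,6-dimethoxyphenoxy)-N-methoxy-N-methylpropanamide | C=CCc1cc(OC)c(O[C@@H](C)C(=O)N(C)OC)c(OC)c1 | intermediate
5 | ethynylmagnesium bromide | C#C[Mg]Br | starting material
6 | (S)-4-(4-allyl-2,6-dimethoxyphenoxy)pent-1-yn-3-one | C=CCc1cc(OC)c(O[C@@H](C)C(=O)C#C)c(OC)c1 | intermediate
7 | 2,3-dimethoxybuta-1,3-diene | C=C(OC)C(=C)OC | starting material
8 | (S)-2-(4-allyl-2,6-dimethoxyphenoxy)-1-(4,5-dimethoxycyclohexa-1,4-dien-1-yl)propan-1-one | C=CCc1cc(OC)c(O[C@@H](C)C(=O)C2=CCC(OC)=C(OC)C2)c(OC)c1 | intermediate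
9 | (S)-2-(4-allyl-2,6-dimethoxyphenoxy)-1-(3,4-dimethoxyphenyl)propan-1-one | C=CCc1cc(OC)c(O[C@@H](C)C(=O)c2ccc(OC)c(OC)c2)c(OC)c1 | intermediate
10 | (1R,2S)-2-(4-allyl-2,6-dimethoxyphenoxy)-1-(3,4-dimethoxyphenyl)propan-1-ol | C=CCc1cc(OC)c(O[C@@H](C)[C@H](O)c2ccc(OC)c(OC)c2)c(OC)c1 | intermediate
11 | Maceneolignan H, (1R,2S)-2-(4-allyl-2,6-dimethoxyphenoxy)-1-(3,4-dimethoxyphenyl)propyl acetate | C=CCc1cc(OC)c(O[C@@H](C)[C@H](OC(C)=O)c2ccc(OC)c(OC)c2)c(OC)c1 | target

**Step count**

Total step count: 7
Longest linear sequence: 7 steps (from 1 and 2 to 11)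

**Steps most likely to fail**

Step 4 (key step). The cycloaddition may be slow enough that thermal polymerisation of the diene or of the terminal ynone takes over. The bis(enol ether) adduct may hydrolyse on trace acid, or C8 may lose configurational purity on long heating. Fallback: the ring A carbons are brought in as an intact aryl nucleophile. Weinreb amide 4 is treated in THF at 0 °C with 3,4-dimethoxyphenylmagnesium bromide F1, made from 4-bromo-1,2-dimethoxybenzene and Mg turnings in THF. This Weinreb ketone synthesis should give aryl ketone 9 directly, so the route is rejoined at 9 and steps 3 to 5 are bypassed.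

Step 3. On quench the liberated N,O-dimethylhydroxylamine may add in conjugate fashion to the new ynone, and the terminal ynone may oligomerise on concentration. Fallback: amide 4 is reduced with i-Bu2AlH (THF, −78 °C) to (S)-2-(4-allyl-2,6-dimethoxyphenoxy)propanal F2. Ethynylmagnesium bromide 5 is added at −78 °C to give (4S)-4-(4-allyl-2,6-dimethoxyphenoxy)pent-1-yn-3-ol F3 as a mixture of carbinol epimers, which does not matter because that centre is then oxidised. Dess–Martin periodinane with NaHCO3 in CH2Cl2 at 0 °C should then deliver ynone 6 under neutral, amine-free conditions, and the route is rejoined at 6.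

Step 6. Facial selectivity may be poor if the weakly basic, doubly flanked aryl ether oxygen does not hold zinc in a five-membered chelate, so that open Felkin–Anh attack competes. Fallback: the opposite sense of induction is used on purpose and then corrected by inversion. Ketone 9 is reduced under non-chelating Felkin–Anh control with LiBH(s-Bu)3 (THF, −78 °C) to the threo alcohol (1S,2S)-2-(4-allyl-2,6-dimethoxyphenoxy)-1-(3,4-dimethoxyphenyl)propan-1-ol F4. A Mitsunobu reaction with 4-nitrobenzoic acid (PPh3, DIAD, toluene, 0 °C) inverts C7 to give (1R,2S)-2-(4-allyl-2,6-dimethoxyphenoxy)-1-(3,4-dimethoxyphenyl)propyl 4-nitrobenzoate F5. Methanolysis (K2CO3, MeOH, rt) should then give erythro alcohol 10, where the route is rejoined; any threo alcohol separated from an unselective run of step 6 can be recycled the same way.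

**Further compounds**

F1 | step 4 | 3,4-dimethoxyphenylmagnesium bromide | COc1ccc([Mg]Br)cc1OC
F2 | step 3 | (S)-2-(4-allyl-2,6-dimethoxyphenoxy)propanal | C=CCc1cc(OC)c(O[C@@H](C)C=O)c(OC)c1
F3 | step 3 | (4S)-4-(4-allyl-2,6-dimethoxyphenoxy)pent-1-yn-3-ol (both C3 epimers) | C=CCc1cc(OC)c(O[C@@H](C)C(O)C#C)c(OC)c1
F4 | step 6 | (1S,2S)-2-(4-allyl-2,6-dimethoxyphenoxy)-1-(3,4-dimethoxyphenyl)propan-1-ol | C=CCc1cc(OC)c(O[C@@H](C)[C@@H](O)c2ccc(OC)c(OC)c2)c(OC)c1
F5 | step 6 | (1R,2S)-2-(4-allyl-2,6-dimethoxyphenoxy)-1-(3,4-dimethoxyphenyl)propyl 4-nitrobenzoate | C=CCc1cc(OC)c(O[C@@H](C)[C@H](OC(=O)c2ccc(cc2)[N+](=O)[O-])c2ccc(OC)c(OC)c2)c(OC)c1
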